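**Remark on the chemistry.** Lignan numbering is used: ring A is C1–C6, the chain is C7–C9, ring B is primed, C7' is the ketone carbon and C8' its CH2OH carbon. Both enantiomers of the glycerate acetonide ester are assumed to be on sale; the (S)-ester is the one whose stereocentre maps onto C8.

## The problem

The target is an acyclic 8-O-4' neolignan. It is a guaiacylglycerol (ring A with the chain C7–C9) whose C8 oxygen is bound to C4' of ring B, and ring B carries methoxy groups at C3' and C5' and a hydroxyacetyl group (C7'=O, C8'H2–OH) at C1'. No ring has to be built. The difficulty is the C8–O–C4' ether, which joins a secondary carbon flanked by two oxygen-bearing carbons to an aryl carbon shielded by two ortho methoxy groups. The two adjacent stereocentres, C7 (R) and C8 (S), stand in the erythro relation. C8 can be bought from the chiral pool and, as an α-oxygen, can direct a chelated hydride onto a C7 ketone; control in the other direction would need a substitution at C8. The fragile parts are the free para-hydroxybenzyl alcohol (ionisation at C7 under acid, quinone-methide chemistry under base), the β-aryl ether (lost or epimerised as soon as C8 lies next to a carbonyl), the α-hydroxy ketone on ring B and the free phenol, so these should be unmasked last and near neutrality. The feature that opens the chosen key step is C4' itself. It has no ortho hydrogen (C3' and C5' bear OMe), so an aryne cannot form, and it lies para to the acyl carbon C7'. Ring B is therefore electron-poor enough to be handed from trivalent iodine to O8 without the C8–O bond ever being broken.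

## Retrosynthesis

**22 ⇒ 21.** Only Si–O bonds are cut: the silylene across O7/O9 and the silyl ether on the ring-A phenol. This keeps the phenol, the benzylic carbinol, the primary alcohol and the finished hydroxy ketone apart until the last step. Precursor 21 already holds every carbon and both stereocentres. The forward reaction must be a fluoride cleavage that is neither basic nor strongly acidic.

**21 ⇒ 20 ⇒ 19 ⇒ 18.** The C7'–C8' bond is cut, giving aldehyde 20 plus one carbon of formaldehyde. 20 is traced through benzylic alcohol 19 to methyl ester 18. Carrying an acetyl or hydroxyacetyl group through the ether formation was rejected because an enolisable ketone would not survive a sodium alkoxide and an electrophilic iodonium salt. The ester is not enolisable, it is the para acceptor the key step needs, and it is already present in the commercial bromide 11. The forward step is a carbene-catalysed hydroxymethylation, in which the aryl aldehyde must act as acyl donor and formaldehyde as acceptor.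

**18 ⇒ 10 + 15 (key disconnection).** The O8–C4' bond is cut on the aryl side. The neighbouring cut, C8–O, would mean an SN2 or Mitsunobu displacement at a carbon flanked by two C–O bonds by a weak, hindered 2,6-dimethoxyphenol nucleophile, with inversion and competing elimination. The other classical route passes through an α-aryloxy ketone whose C8 epimerises. Cutting on the aryl side leaves the C8–O bond intact, so both stereocentres are settled before the fragments meet. The precursors are of similar size: alcohol 10 holds all the stereochemistry and iodonium salt 15 is achiral. The forward reaction must transfer the ester-bearing aryl, not the dummy aryl, to a hindered secondary alkoxide, and O8 must be the only nucleophilic oxygen.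

**15 ⇒ 12 + 13; 12 ⇒ 11.** The bond between iodine and the trimethoxyphenyl ligand is cut. Iodide 12 is oxidised at iodine and then attacked by 1,3,5-trimethoxybenzene 13. The dummy is chosen because it is more electron-rich than ring B and has no hydrogen ortho to iodine. Iodide 12 comes from commercial bromide 11 by halogen exchange, since only the iodide can be raised to the hypervalent state.

**10 ⇒ 9 ⇒ 8.** The two Si–O bonds of the silylene are cut to give triol 9, and the 8,9-acetonide is put back to give 8. A cyclic silylene was preferred to two open silyl ethers for three reasons. It cannot migrate to the neighbouring alkoxide without contracting to a strained five-membered ring. One reagent singles out O8 by ring size. It leaves with the phenol silyl ether under fluoride. The forward reaction must bridge the 1,3-pair O7/O9 and not the 1,2-pair O8/O9.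

**8 ⇒ 7.** The C7–H bond is cut: the carbinol comes from aryl ketone 7 by chelation-controlled reduction, so C8 sets C7. An aldol-type cut of C7–C8 would have created both centres at once and required external control of both.

**7 ⇒ 2 + 4; 4 ⇐ 3; 2 ⇐ 1.** The C1–C7 bond is cut into an aryllithium from bromide 2 and Weinreb amide 4. Amide 4 comes in one step from pool ester 3, which supplies C7–C9 and the C8 configuration. Bromide 2 is the silyl ether of commercial phenol 1. The forward step must stop at the ketone and must not enolise it.

## Roads not taken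

**Alternative 1:** The cut is C7–H with C8 left free to epimerise. A ketoreductase with NADPH would reduce the racemic α-aryloxy β-keto ester A1 under dynamic kinetic resolution to the (2R,3R)-erythro hydroxy ester A2, setting both centres in one catalytic step.
- Merits: the crowded ether bond of A1 would be made by phenoxide alkylation at an activated α-carbon, a far better founded reaction than step 9. The configurational lability of A1 becomes an asset. The route is probably shorter than the chosen one.
- Weak points: the plan depends on finding an enzyme that accepts a ketone flanked by two bulky aryl-bearing groups and gives the anti product of the right absolute sense; neither can be predicted from structure. After A2 the ester must be reduced in a β-hydroxy α-aryloxy ester that is prone to retro-aldol cleavage. A ketal must then be removed with acid beside the benzylic carbinol, and a benzyl ether hydrogenolysed beside an aryl ketone and a benzylic alcohol.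
- Comparison: in step count and in the safety of the ether formation this road is better. The chosen plan sets against it a configuration that rests on the chiral pool and a predictable chelate, and an end game that needs only fluoride.

**Alternative 2:** The cut is C1–C7. Bromide 2 would be lithiated with n-BuLi and transmetalated with ClTi(OiPr)3, and the resulting non-basic aryl nucleophile added to the (S)-α-aryloxy aldehyde A3 under polar Felkin–Anh control to give the erythro adduct A4.
- Merits: the fragments join by C–C bond formation, and the hindered ether is already in A3, having been made at the easiest possible carbon. The ring-B aldehyde is carried as a dioxolane, closer to the final oxidation state than ester 18.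
- Weak points: the C8–H of A3 lies α to an aldehyde and carries an aryloxy group, so racemisation and β-elimination of the C9 silyloxy group threaten during its preparation and use. The enantiopurity of C8 depends on a lipase desymmetrisation upstream. Felkin–Anh selectivity of aryl nucleophiles toward α-oxygenated aldehydes is substrate-dependent and here must deliver one diastereomer.
- Comparison: the ether bond is better founded than in the chosen plan. Against that, in the chosen plan C8 is never α to an aldehyde and is an aryl ether only after C7 is already a carbinol, and C7 is set by chelation, which is usually the more reliable form of 1,2-induction.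

**Alternative 3:** The cuts are C7–O and C8–H. IpcBH2 would add to the (Z)-aryl enol ether A5 with boron at C7 (benzylic and β to the ether oxygen) and hydrogen at C8 from one face; NaBO3 would then replace boron by hydroxyl with retention to give A6.
- Merits: syn addition to a Z-alkene fixes the erythro relation by mechanism. Both stereocentres arise from an achiral precursor under reagent control, and the ring-B side chain is already in place as a ketal.
- Weak points: the Z geometry of A5 must be secured, since the E isomer gives threo. The enantioselectivity of IpcBH2 on a trisubstituted aryl enol ether of this size is uncertain. The intermediate borane carries boron and an aryloxy group on adjacent carbons and can eliminate, which would expel ring B. The ketal must finally be removed with acid beside the sensitive benzylic carbinol.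
- Comparison: this is potentially the shortest route to the stereodiad and the only one that creates it from achiral material. The chosen plan gives up that economy for a certain absolute configuration and pays with a less closely modelled bond formation in step 9.

Key step: step 9

## Route

Step 1
Reactants: 1 4-bromo-2-methoxyphenol
Product: 2 (4-bromo-2-methoxyphenoxy)triisopropylsilane
Conditions: TIPSCl, imidazole, DMF, rt
Reagents that add atoms: chlorotriisopropylsilane, CC(C)[Si](Cl)(C(C)C)C(C)C
Why: Imidazole-promoted silylation of a phenol; the bulky aryl silyl ether should tolerate n-BuLi, hydride reagents and the sodium alkoxide of step 9, and it leaves with fluoride at the end.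

Step 2
Reactants: 3 methyl (4S)-2,2-dimethyl-1,3-dioxolane-4-carboxylate
Product: 4 (4S)-N-methoxy-N,2,2-trimethyl-1,3-dioxolane-4-carboxamide
Conditions: MeNH(OMe)·HCl, iPrMgCl, THF, −20 °C
Reagents that add atoms: N,O-dimethylhydroxylamine hydrochloride, CNOC.Cl
Why: Direct aminolysis of the ester by the chloromagnesium amide of N,O-dimethylhydroxylamine (Weinreb amide formation); at −20 °C the α-stereocentre should not be deprotonated.

Step 3
Reactants: 2 (4-bromo-2-methoxyphenoxy)triisopropylsilane; 4 (4S)-N-methoxy-N,2,2-trimethyl-1,3-dioxolane-4-carboxamide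
Product: 7 [(4S)-2,2-dimethyl-1,3-dioxolan-4-yl][3-methoxy-4-(triisopropylsilyloxy)phenyl]methanone, via aryllithium 5 (not isolated), via lithium hemiaminal adduct 6 (not isolated)
Conditions: n-BuLi, THF, −78 °C; then 4, −78 → −40 °C; aq. NH4Cl
Reagents that add atoms: none
Why: Bromine–lithium exchange followed by Weinreb ketone synthesis; the chelated tetrahedral adduct 6 prevents a second addition and keeps the α-alkoxy ketone masked until the cold quench, which protects C8 from enolisation.

Step 4
Reactants: 7 [(4S)-2,2-dimethyl-1,3-dioxolan-4-yl][3-methoxy-4-(triisopropylsilyloxy)phenyl]methanone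
Product: 8 (R)-[(4S)-2,2-dimethyl-1,3-dioxolan-4-yl][3-methoxy-4-(triisopropylsilyloxy)phenyl]methanol (anti, erythro)
Conditions: Zn(BH4)2, Et2O, −30 → 0 °C
Reagents that add atoms: none
Why: Chelation-controlled (Cram-chelate) reduction: divalent zinc bridges the carbonyl oxygen and the α-oxygen of the dioxolane, and hydride enters from the face opposite the ring CH2, so C8 (S) sets C7 as R and the anti alcohol should predominate.

Step 5
Reactants: 8 (R)-[(4S)-2,2-dimethyl-1,3-dioxolan-4-yl][3-methoxy-4-(triisopropylsilyloxy)phenyl]methanol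
Product: 9 (1R,2S)-1-[3-methoxy-4-(triisopropylsilyloxy)phenyl]propane-1,2,3-triol
Conditions: AcOH/H2O/THF (3:1:1), 40 °C
Reagents that add atoms: none
Why: Acid-catalysed hydrolysis of a terminal isopropylidene acetal; aqueous acetic acid should be too weak to ionise the benzylic carbinol (β-oxygenated, para oxygen silylated) or to cleave the aryl silyl ether.

Step 6
Reactants: 9 (1R,2S)-1-[3-methoxy-4-(triisopropylsilyloxy)phenyl]propane-1,2,3-triol
Product: 10 (4R,5S)-2,2-di-tert-butyl-4-[3-methoxy-4-(triisopropylsilyloxy)phenyl]-1,3,2-dioxasilinan-5-ol (trans)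
Conditions: tBu2Si(OTf)2, 2,6-lutidine, DMF, −40 → 0 °C
Reagents that add atoms: di-tert-butylsilyl bis(trifluoromethanesulfonate), CC(C)(C)[Si](OS(=O)(=O)C(F)(F)F)(OS(=O)(=O)C(F)(F)F)C(C)(C)C
Why: Cyclic silylene formation: the primary O9 is silylated first, and closure onto O7 gives a six-membered chair with aryl and hydroxyl both equatorial, whereas closure onto O8 would give a strained five-membered ring; O8 is left as the only free hydroxyl.

Step 7
Reactants: 11 methyl 4-bromo-3,5-dimethoxybenzoate
Product: 12 methyl 4-iodo-3,5-dimethoxybenzoate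
Conditions: CuI (10 mol%), trans-N,N'-dimethylcyclohexane-1,2-diamine (20 mol%), NaI, 1,4-dioxane, 110 °C
Reagents that add atoms: sodium iodide, [Na+].[I-]
Why: Copper-catalysed aromatic Finkelstein reaction, driven by precipitation of NaBr from dioxane; the ester is inert to these conditions and the iodide is needed because only it can be oxidised to trivalent iodine.

Step 8
Reactants: 12 methyl 4-iodo-3,5-dimethoxybenzoate; 13 1,3,5-trimethoxybenzene
Product: 15 [2,6-dimethoxy-4-(methoxycarbonyl)phenyl](2,4,6-trimethoxyphenyl)iodonium tosylate, via hydroxy(tosyloxy)iodoarene 14 (not isolated)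
Conditions: mCPBA, TsOH·H2O, MeCN, 60 °C; then 13, rt; Et2O
Reagents that add atoms: p-toluenesulfonic acid monohydrate, Cc1ccc(cc1)S(=O)(=O)O.O
Why: One-pot diaryliodonium synthesis: the peracid with TsOH oxidises the aryl iodide to the [hydroxy(tosyloxy)iodo]arene 14, whose electrophilic iodine substitutes the very electron-rich arene 13 at its only type of free position; the salt should precipitate on adding ether.

Step 9
Reactants: 10 (4R,5S)-2,2-di-tert-butyl-4-[3-methoxy-4-(triisopropylsilyloxy)phenyl]-1,3,2-dioxasilinan-5-ol; 15 [2,6-dimethoxy-4-(methoxycarbonyl)phenyl](2,4,6-trimethoxyphenyl)iodonium tosylate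
Product: 18 methyl 4-({(4R,5S)-2,2-di-tert-butyl-4-[3-methoxy-4-(triisopropylsilyloxy)phenyl]-1,3,2-dioxasilinan-5-yl}oxy)-3,5-dimethoxybenzoate, via sodium alkoxide 16 (not isolated), via alkoxy(diaryl)iodane 17 (not isolated)
Conditions: NaH, tBuOMe, 0 °C → rt; then 15, 50 °C
Reagents that add atoms: none
Why: NaH converts the only free hydroxyl into sodium alkoxide 16, which displaces tosylate at trivalent iodine to give the T-shaped λ3-iodane 17; ligand coupling at the ipso carbon of the ester-bearing ring then forms the O8–C4' bond and releases 2-iodo-1,3,5-trimethoxybenzene, iodine falling to the monovalent state. The closest known reaction type is the metal-free O-arylation of aliphatic, including secondary, alkoxides with diaryliodonium salts that carry a 2,4,6-trimethoxyphenyl dummy ligand; what lies beyond the close models is that the transferred aryl itself has two ortho methoxy groups. No ring closes and no stereocentre is created: the C8–O bond is never broken, so C8 (S) and C7 (R) pass through unchanged. Aryl chemoselectivity is needed and is secured by the para ester: both aryl ligands have the same ortho pattern, so steric ortho effects cancel, and the negative charge that builds up at the ipso carbon during coupling is stabilised on ring B (para CO2Me) and destabilised on the dummy (para OMe). Site selectivity for O8 is secured by the silylene, which ties up O7 and O9 and cannot shift to the neighbouring alkoxide without contracting to a strained five-membered ring; the phenol is silylated. Neither aryl ligand has a hydrogen ortho to iodine, so no aryne pathway exists, and the ester cannot be enolised.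

Step 10
Reactants: 18 methyl 4-({(4R,5S)-2,2-di-tert-butyl-4-[3-methoxy-4-(triisopropylsilyloxy)phenyl]-1,3,2-dioxasilinan-5-yl}oxy)-3,5-dimethoxybenzoate
Product: 19 [4-({(4R,5S)-2,2-di-tert-butyl-4-[3-methoxy-4-(triisopropylsilyloxy)phenyl]-1,3,2-dioxasilinan-5-yl}oxy)-3,5-dimethoxyphenyl]methanol
Conditions: iBu2AlH, CH2Cl2, −78 → −20 °C; aq. KNaC4H4O6 (tartrate)
Reagents that add atoms: none
Why: Hydride reduction of an aryl methyl ester to the benzylic alcohol; silyl ether, silylene and the alkyl aryl ether are inert to iBu2AlH at low temperature.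

Step 11
Reactants: 19 [4-({(4R,5S)-2,2-di-tert-butyl-4-[3-methoxy-4-(triisopropylsilyloxy)phenyl]-1,3,2-dioxasilinan-5-yl}oxy)-3,5-dimethoxyphenyl]methanol
Product: 20 4-({(4R,5S)-2,2-di-tert-butyl-4-[3-methoxy-4-(triisopropylsilyloxy)phenyl]-1,3,2-dioxasilinan-5-yl}oxy)-3,5-dimethoxybenzaldehyde
Conditions: MnO2, CH2Cl2, rt
Reagents that add atoms: none
Why: MnO2 oxidation is selective for benzylic alcohols and stops at the aldehyde under neutral conditions; the C7 benzylic oxygen is silylated and cannot react.

Step 12
Reactants: 20 4-({(4R,5S)-2,2-di-tert-butyl-4-[3-methoxy-4-(triisopropylsilyloxy)phenyl]-1,3,2-dioxasilinan-5-yl}oxy)-3,5-dimethoxybenzaldehyde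
Product: 21 1-[4-({(4R,5S)-2,2-di-tert-butyl-4-[3-methoxy-4-(triisopropylsilyloxy)phenyl]-1,3,2-dioxasilinan-5-yl}oxy)-3,5-dimethoxyphenyl]-2-hydroxyethan-1-one
Conditions: 3-benzyl-5-(2-hydroxyethyl)-4-methylthiazolium chloride (20 mol%), iPr2NEt, (CH2O)n, THF, 60 °C
Reagents that add atoms: paraformaldehyde, reacting as formaldehyde, C=O
Why: Carbene-catalysed cross-acyloin reaction (hydroxymethylation): the thiazolylidene adds to the aryl aldehyde, the resulting acyl-anion equivalent attacks formaldehyde as the more electrophilic partner, and release of the catalyst gives the aryl hydroxymethyl ketone. No stereocentre is formed and the mild amine base should leave both silicon groups untouched.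

Step 13
Reactants: 21 1-[4-({(4R,5S)-2,2-di-tert-butyl-4-[3-methoxy-4-(triisopropylsilyloxy)phenyl]-1,3,2-dioxasilinan-5-yl}oxy)-3,5-dimethoxyphenyl]-2-hydroxyethan-1-one
Product: 22 1-(4-{[(1R,2S)-1,3-dihydroxy-1-(4-hydroxy-3-methoxyphenyl)propan-2-yl]oxy}-3,5-dimethoxyphenyl)-2-hydroxyethan-1-one (target, 7R,8S, erythro)
Conditions: HF·pyridine, pyridine, THF, 0 °C → rt
Reagents that add atoms: none
Why: Fluoride cleaves the silylene and the aryl silyl ether in one operation; buffered HF·pyridine should be neither basic enough to enolise the hydroxy ketone or start quinone-methide chemistry nor acidic enough to ionise C7, so both stereocentres should emerge intact.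

## Compound list

1 | 4-bromo-2-methoxyphenol | COc1cc(Br)ccc1O | starting material
2 | (4-bromo-2-methoxyphenoxy)triisopropylsilane | COc1cc(Br)ccc1O[Si](C(C)C)(C(C)C)C(C)C | intermediate
3 | methyl (4S)-2,2-dimethyl-1,3-dioxolane-4-carboxylate | COC(=O)[C@@H]1COC(C)(C)O1 | starting material
4 | (4S)-N-methoxy-N,2,2-trimethyl-1,3-dioxolane-4-carboxamide | CON(C)C(=O)[C@@H]1COC(C)(C)O1 | intermediate
5 | [3-methoxy-4-(triisopropylsilyloxy)phenyl]lithium | COc1cc([Li])ccc1O[Si](C(C)C)(C(C)C)C(C)C | intermediate (not isolated)
6 | lithium [(4S)-2,2-dimethyl-1,3-dioxolan-4-yl][methoxy(methyl)amino][3-methoxy-4-(triisopropylsilyloxy)phenyl]methanolate (tetrahedral adduct, either configuration at the new carbon) | COc1cc(C([O-])(N(C)OC)[C@@H]2COC(C)(C)O2)ccc1O[Si](C(C)C)(C(C)C)C(C)C.[Li+] | intermediate (not isolated)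
7 | [(4S)-2,2-dimethyl-1,3-dioxolan-4-yl][3-methoxy-4-(triisopropylsilyloxy)phenyl]methanone | COc1cc(C(=O)[C@@H]2COC(C)(C)O2)ccc1O[Si](C(C)C)(C(C)C)C(C)C | intermediate
8 | (R)-[(4S)-2,2-dimethyl-1,3-dioxolan-4-yl][3-methoxy-4-(triisopropylsilyloxy)phenyl]methanol | COc1cc([C@@H](O)[C@@H]2COC(C)(C)O2)ccc1O[Si](C(C)C)(C(C)C)C(C)C | intermediate
9 | (1R,2S)-1-[3-methoxy-4-(triisopropylsilyloxy)phenyl]propane-1,2,3-triol | COc1cc([C@@H](O)[C@@H](O)CO)ccc1O[Si](C(C)C)(C(C)C)C(C)C | intermediate
10 | (4R,5S)-2,2-di-tert-butyl-4-[3-methoxy-4-(triisopropylsilyloxy)phenyl]-1,3,2-dioxasilinan-5-ol | COc1cc([C@H]2O[Si](C(C)(C)C)(C(C)(C)C)OC[C@@H]2O)ccc1O[Si](C(C)C)(C(C)C)C(C)C | intermediate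
11 | methyl 4-bromo-3,5-dimethoxybenzoate | COC(=O)c1cc(OC)c(Br)c(OC)c1 | starting material
12 | methyl 4-iodo-3,5-dimethoxybenzoate | COC(=O)c1cc(OC)c(I)c(OC)c1 | intermediate
13 | 1,3,5-trimethoxybenzene | COc1cc(OC)cc(OC)c1 | starting material
14 | methyl 4-[hydroxy(tosyloxy)-λ3-iodanyl]-3,5-dimethoxybenzoate | COC(=O)c1cc(OC)c(I(O)OS(=O)(=O)c2ccc(C)cc2)c(OC)c1 | intermediate (not isolated)
15 | [2,6-dimethoxy-4-(methoxycarbonyl)phenyl](2,4,6-trimethoxyphenyl)iodonium tosylate | COC(=O)c1cc(OC)c([I+]c2c(OC)cc(OC)cc2OC)c(OC)c1.Cc1ccc(cc1)S(=O)(=O)[O-] | intermediate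
16 | sodium (4R,5S)-2,2-di-tert-butyl-4-[3-methoxy-4-(triisopropylsilyloxy)phenyl]-1,3,2-dioxasilinan-5-olate | COc1cc([C@H]2O[Si](C(C)(C)C)(C(C)(C)C)OC[C@@H]2[O-])ccc1O[Si](C(C)C)(C(C)C)C(C)C.[Na+] | intermediate (not isolated)
17 | {[(4R,5S)-2,2-di-tert-butyl-4-[3-methoxy-4-(triisopropylsilyloxy)phenyl]-1,3,2-dioxasilinan-5-yl]oxy}[2,6-dimethoxy-4-(methoxycarbonyl)phenyl](2,4,6-trimethoxyphenyl)-λ3-iodane | COc1cc([C@H]2O[Si](C(C)(C)C)(C(C)(C)C)OC[C@@H]2OI(c3c(OC)cc(C(=O)OC)cc3OC)c3c(OC)cc(OC)cc3OC)ccc1O[Si](C(C)C)(C(C)C)C(C)C | intermediate (not isolated)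
18 | methyl 4-({(4R,5S)-2,2-di-tert-butyl-4-[3-methoxy-4-(triisopropylsilyloxy)phenyl]-1,3,2-dioxasilinan-5-yl}oxy)-3,5-dimethoxybenzoate | COc1cc([C@H]2O[Si](C(C)(C)C)(C(C)(C)C)OC[C@@H]2Oc3c(OC)cc(C(=O)OC)cc3OC)ccc1O[Si](C(C)C)(C(C)C)C(C)C | intermediate
19 | [4-({(4R,5S)-2,2-di-tert-butyl-4-[3-methoxy-4-(triisopropylsilyloxy)phenyl]-1,3,2-dioxasilinan-5-yl}oxy)-3,5-dimethoxyphenyl]methanol | COc1cc([C@H]2O[Si](C(C)(C)C)(C(C)(C)C)OC[C@@H]2Oc3c(OC)cc(CO)cc3OC)ccc1O[Si](C(C)C)(C(C)C)C(C)C | intermediate
20 | 4-({(4R,5S)-2,2-di-tert-butyl-4-[3-methoxy-4-(triisopropylsilyloxy)phenyl]-1,3,2-dioxasilinan-5-yl}oxy)-3,5-dimethoxybenzaldehyde | COc1cc([C@H]2O[Si](C(C)(C)C)(C(C)(C)C)OC[C@@H]2Oc3c(OC)cc(C=O)cc3OC)ccc1O[Si](C(C)C)(C(C)C)C(C)C | intermediate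
21 | 1-[4-({(4R,5S)-2,2-di-tert-butyl-4-[3-methoxy-4-(triisopropylsilyloxy)phenyl]-1,3,2-dioxasilinan-5-yl}oxy)-3,5-dimethoxyphenyl]-2-hydroxyethan-1-one | COc1cc([C@H]2O[Si](C(C)(C)C)(C(C)(C)C)OC[C@@H]2Oc3c(OC)cc(C(=O)CO)cc3OC)ccc1O[Si](C(C)C)(C(C)C)C(C)C | intermediate
22 | 1-(4-{[(1R,2S)-1,3-dihydroxy-1-(4-hydroxy-3-methoxyphenyl)propan-2-yl]oxy}-3,5-dimethoxyphenyl)-2-hydroxyethan-1-one | COc1cc([C@@H](O)[C@H](CO)Oc2c(OC)cc(C(=O)CO)cc2OC)ccc1O | target

## Step count and least certain steps

Total: 13 steps. Longest linear sequence: 10 steps (3 → 4 → 7 → 8 → 9 → 10 → 18 → 19 → 20 → 21 → 22; the branch from 1 through 2 is equally long; the ring-B branch 11 → 12 → 15 joins at step 9).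

**Step 9 (key step).** Ligand coupling at an ipso carbon flanked by two methoxy groups may be slow. Two competing processes could then take over: oxidation of the alkoxide by trivalent iodine (loss of hydride from C8) and transfer of the trimethoxyphenyl ligand. A third danger is base-induced transfer of silicon from the phenol or the silylene to the alkoxide, which would scramble the arylation site. The fallback gives up the aryl-side cut and forms the C8–O bond by double inversion; it sets out from 10 and returns at 18. Mitsunobu reaction of 10 with chloroacetic acid (PPh3, DIAD) should give (4R,5R)-2,2-di-tert-butyl-4-[3-methoxy-4-(triisopropylsilyloxy)phenyl]-1,3,2-dioxasilinan-5-yl chloroacetate F1. Methanolysis with Et3N/MeOH should free the cis (threo) alcohol, (4R,5R)-2,2-di-tert-butyl-4-[3-methoxy-4-(triisopropylsilyloxy)phenyl]-1,3,2-dioxasilinan-5-ol F2. A second Mitsunobu reaction with methyl 4-hydroxy-3,5-dimethoxybenzoate should invert C8 back to S and give 18.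

**Step 12.** The electron-rich, para-alkoxy aldehyde may form the carbene adduct slowly. Self-condensation of formaldehyde, homo-benzoin coupling or a second hydroxymethylation of the product could then compete. The fallback builds the side chain by enolate oxidation; it sets out from 20 and returns at 21. MeMgBr should give 1-[4-({(4R,5S)-2,2-di-tert-butyl-4-[3-methoxy-4-(triisopropylsilyloxy)phenyl]-1,3,2-dioxasilinan-5-yl}oxy)-3,5-dimethoxyphenyl]ethan-1-ol F3 (both carbinol epimers). MnO2 should give the corresponding methyl ketone, 1-[4-({(4R,5S)-2,2-di-tert-butyl-4-[3-methoxy-4-(triisopropylsilyloxy)phenyl]-1,3,2-dioxasilinan-5-yl}oxy)-3,5-dimethoxyphenyl]ethan-1-one F4. TMSOTf/Et3N should give its trimethylsilyl enol ether F5. Rubottom oxidation (mCPBA, NaHCO3, CH2Cl2, 0 °C) with mildly acidic removal of the migrated trimethylsilyl group should then give 21.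

**Step 6.** Ring closure onto O8 may compete with closure onto O7, giving the five-membered silylene or oligomeric silylation. The fallback attaches silicon to O7 first, so that the ring-size choice lies between a primary hydroxyl closing a six-membered ring and a secondary one closing a five-membered ring. It sets out from 8 and returns at 10. tBu2Si(H)Cl/imidazole should give (4S)-4-{(R)-[(di-tert-butylsilyl)oxy][3-methoxy-4-(triisopropylsilyloxy)phenyl]methyl}-2,2-dimethyl-1,3-dioxolane F6. Aqueous acetic acid should free (2S,3R)-3-[(di-tert-butylsilyl)oxy]-3-[3-methoxy-4-(triisopropylsilyloxy)phenyl]propane-1,2-diol F7. Alkoxide-catalysed dehydrogenative Si–O coupling (catalytic NaH, THF) should close the Si–H bond onto O9 and give 10.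

**Step 7.** Halogen exchange at a bromide flanked by two methoxy groups may stall, leaving a bromide/iodide mixture. The fallback replaces copper catalysis by halogen–magnesium exchange, which the two ortho oxygens and the para ester favour; it sets out from 11 and returns at 12. iPrMgCl·LiCl (THF, −20 °C) should give [2,6-dimethoxy-4-(methoxycarbonyl)phenyl]magnesium chloride F8, which is quenched with I2 to give 12.

**Step 4.** Facial selectivity may be insufficient if an open transition state or chelation through the β-oxygen competes with the α-chelate, which would contaminate 8 with the syn (threo) alcohol. The fallback uses reagent control in place of substrate control; it sets out from 7 and returns at 8. CBS reduction with (R)-2-methyl-CBS-oxazaborolidine and BH3·SMe2 should deliver hydride to the face that gives the (R)-carbinol, provided the aryl group takes the large-group position. No new compound is made (F0).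

## Further compounds

F1 | step 9 | (4R,5R)-2,2-di-tert-butyl-4-[3-methoxy-4-(triisopropylsilyloxy)phenyl]-1,3,2-dioxasilinan-5-yl chloroacetate | COc1cc([C@H]2O[Si](C(C)(C)C)(C(C)(C)C)OC[C@H]2OC(=O)CCl)ccc1O[Si](C(C)C)(C(C)C)C(C)C
F2 | step 9 | (4R,5R)-2,2-di-tert-butyl-4-[3-methoxy-4-(triisopropylsilyloxy)phenyl]-1,3,2-dioxasilinan-5-ol | COc1cc([C@H]2O[Si](C(C)(C)C)(C(C)(C)C)OC[C@H]2O)ccc1O[Si](C(C)C)(C(C)C)C(C)C
F3 | step 12 | 1-[4-({(4R,5S)-2,2-di-tert-butyl-4-[3-methoxy-4-(triisopropylsilyloxy)phenyl]-1,3,2-dioxasilinan-5-yl}oxy)-3,5-dimethoxyphenyl]ethan-1-ol | COc1cc([C@H]2O[Si](C(C)(C)C)(C(C)(C)C)OC[C@@H]2Oc3c(OC)cc(C(C)O)cc3OC)ccc1O[Si](C(C)C)(C(C)C)C(C)C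
F4 | step 12 | 1-[4-({(4R,5S)-2,2-di-tert-butyl-4-[3-methoxy-4-(triisopropylsilyloxy)phenyl]-1,3,2-dioxasilinan-5-yl}oxy)-3,5-dimethoxyphenyl]ethan-1-one | COc1cc([C@H]2O[Si](C(C)(C)C)(C(C)(C)C)OC[C@@H]2Oc3c(OC)cc(C(C)=O)cc3OC)ccc1O[Si](C(C)C)(C(C)C)C(C)C
F5 | step 12 | trimethylsilyl enol ether of F4, {1-[4-({(4R,5S)-2,2-di-tert-butyl-4-[3-methoxy-4-(triisopropylsilyloxy)phenyl]-1,3,2-dioxasilinan-5-yl}oxy)-3,5-dimethoxyphenyl]ethenyloxy}trimethylsilane | COc1cc([C@H]2O[Si](C(C)(C)C)(C(C)(C)C)OC[C@@H]2Oc3c(OC)cc(C(=C)O[Si](C)(C)C)cc3OC)ccc1O[Si](C(C)C)(C(C)C)C(C)C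
F6 | step 6 | (4S)-4-{(R)-[(di-tert-butylsilyl)oxy][3-methoxy-4-(triisopropylsilyloxy)phenyl]methyl}-2,2-dimethyl-1,3-dioxolane | COc1cc([C@@H](O[SiH](C(C)(C)C)C(C)(C)C)[C@@H]2COC(C)(C)O2)ccc1O[Si](C(C)C)(C(C)C)C(C)C
F7 | step 6 | (2S,3R)-3-[(di-tert-butylsilyl)oxy]-3-[3-methoxy-4-(triisopropylsilyloxy)phenyl]propane-1,2-diol | COc1cc([C@@H](O[SiH](C(C)(C)C)C(C)(C)C)[C@@H](O)CO)ccc1O[Si](C(C)C)(C(C)C)C(C)C
F8 | step 7 | [2,6-dimethoxy-4-(methoxycarbonyl)phenyl]magnesium chloride | COC(=O)c1cc(OC)c([Mg]Cl)c(OC)c1
F0 | step 4 | none | none
A1 | alternative 1 | racemic ethyl 3-(4-benzyloxy-3-methoxyphenyl)-2-[4-(2-hydroxy-1,1-dimethoxyethyl)-2,6-dimethoxyphenoxy]-3-oxopropanoate | COc1cc(C(=O)C(C(=O)OCC)Oc2c(OC)cc(C(OC)(OC)CO)cc2OC)ccc1OCc1ccccc1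
A2 | alternative 1 | ethyl (2R,3R)-3-(4-benzyloxy-3-methoxyphenyl)-3-hydroxy-2-[4-(2-hydroxy-1,1-dimethoxyethyl)-2,6-dimethoxyphenoxy]propanoate | COc1cc([C@@H](O)[C@H](C(=O)OCC)Oc2c(OC)cc(C(OC)(OC)CO)cc2OC)ccc1OCc1ccccc1
A3 | alternative 2 | (2S)-3-(tert-butyldiphenylsilyloxy)-2-[4-(1,3-dioxolan-2-yl)-2,6-dimethoxyphenoxy]propanal | O=C[C@H](CO[Si](c1ccccc1)(c1ccccc1)C(C)(C)C)Oc1c(OC)cc(C2OCCO2)cc1OC
A4 | alternative 2 | (1R,2S)-3-(tert-butyldiphenylsilyloxy)-2-[4-(1,3-dioxolan-2-yl)-2,6-dimethoxyphenoxy]-1-[3-methoxy-4-(triisopropylsilyloxy)phenyl]propan-1-ol | COc1cc([C@@H](O)[C@H](CO[Si](c2ccccc2)(c2ccccc2)C(C)(C)C)Oc2c(OC)cc(C3OCCO3)cc2OC)ccc1O[Si](C(C)C)(C(C)C)C(C)C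
A5 | alternative 3 | (Z)-enol ether, 3-(tert-butyldimethylsilyloxy)-2-{4-[2-(tert-butyldimethylsilyloxy)-1,1-dimethoxyethyl]-2,6-dimethoxyphenoxy}-1-[3-methoxy-4-(triisopropylsilyloxy)phenyl]prop-1-ene | COc1cc(/C=C(/CO[Si](C)(C)C(C)(C)C)Oc2c(OC)cc(C(OC)(OC)CO[Si](C)(C)C(C)(C)C)cc2OC)ccc1O[Si](C(C)C)(C(C)C)C(C)C
A6 | alternative 3 | (1R,2S)-3-(tert-butyldimethylsilyloxy)-2-{4-[2-(tert-butyldimethylsilyloxy)-1,1-dimethoxyethyl]-2,6-dimethoxyphenoxy}-1-[3-methoxy-4-(triisopropylsilyloxy)phenyl]propan-1-ol | COc1cc([C@@H](O)[C@H](CO[Si](C)(C)C(C)(C)C)Oc2c(OC)cc(C(OC)(OC)CO[Si](C)(C)C(C)(C)C)cc2OC)ccc1O[Si](C(C)C)(C(C)C)C(C)C
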